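**Plan**
1. Retrosynthetic cuts: the two aryl–CHO bonds and the three O-methyl groups; the C10–CH3 bond; C9'–aryl and C9'–isobutyl (one quinone methide coupling); then, in one operation, C2–C3 and C4–C5 of the cyclopentane (radical (3+2) annulation with a methacrylamide); last the C1=C5 bond of a cycloheptenone (intramolecular Horner–Wadsworth–Emmons), back to (R)-limonene oxide.
2. Forward order: the seven-membered ring is made first from the opened limonene chain; the five-membered ring second (key step); then the benzylic stereocenter with the arene, the C10 methyl carbinol, double formylation and demethylation.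
3. Enabling feature: ring-fusion carbon C5 lies between C1 (which carries the cyclopentane methylene C2) and the ring methylene C6. A radical at C6 beside a C1–C2–C5 cyclopropane opens to a C2 radical plus a C5=C6 alkene, so C2 can capture C3=C4 and C4 can close 5-exo on C5, the C6 radical ending as the C6 methylene. The carbonyl-level C10 next to C1 then allows the ring fusion to be epimerized to trans.
4. Stereochemistry: C7 from (R)-limonene; a temporary C6–O by D-proline; this hydroxyl directs the cyclopropanation (fixes C1–C2), the ring closure relays to C5 and C4; C1 is corrected thermodynamically; C10 by pseudo-axial methyl delivery; C9' by A(1,3)-controlled addition to the quinone methide.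

Key step: step 10

Remark (numbering): C1 and C5 are the ring-fusion carbons (C1 bonded to C10, C5 bonded to C6); C2, C3, C4 complete the cyclopentane (C4 quaternary); C6–C10 complete the cycloheptane (C7 bears isopropenyl, C10 the methyl carbinol); C9' is the benzylic carbon. Bicyclo[5.3.0]decane names use this numbering.
Remark (assumptions): 1 (cis/trans mixture, 4R), 13 and 16 are taken as purchasable; the trans-fused C10 ketone is assumed to be the more stable C1 epimer.

Step 1
Reactants: 1 (4R)-limonene 1,2-oxide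
Product: 2 (3R)-6-oxo-3-(prop-1-en-2-yl)heptanal
Conditions: H5IO6, THF/H2O, 0 °C to rt
Reagents that add atoms: water, O
Why: Epoxide hydrolysis to the glycol and periodate glycol cleavage (Malaprade reaction) should open the ring between the former alkene carbons, so both epoxide diastereomers converge and the C7 stereocenter and isopropenyl group are untouched.

Step 2
Reactants: 2 (3R)-6-oxo-3-(prop-1-en-2-yl)heptanal
Product: 3 (5R)-7,7-dimethoxy-5-(prop-1-en-2-yl)heptan-2-one
Conditions: HC(OMe)3, MeOH, PPTS (cat.), 0 °C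
Reagents that add atoms: trimethyl orthoformate, COC(OC)OC
Why: Acetalization under mild acid should take the aldehyde selectively because the methyl ketone is much less electrophilic.

Step 3
Reactants: 3 (5R)-7,7-dimethoxy-5-(prop-1-en-2-yl)heptan-2-one
Product: 5 diethyl [(5R)-7,7-dimethoxy-2-oxo-5-(prop-1-en-2-yl)heptyl]phosphonate, via phosphonite 4 (not isolated)
Conditions: LiN(iPr)2, THF, −78 °C; ClP(OEt)2, −78 to 0 °C; then air (O2), rt
Reagents that add atoms: diethyl chlorophosphite, CCOP(Cl)OCC; dioxygen, O=O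
Why: The kinetic enolate forms on the methyl side and the soft trivalent phosphorus chloride should be attacked at carbon (C-phosphinylation of a ketone enolate), air then oxidizing the β-keto phosphonite to the β-keto phosphonate.

Step 4
Reactants: 5 diethyl [(5R)-7,7-dimethoxy-2-oxo-5-(prop-1-en-2-yl)heptyl]phosphonate
Product: 6 diethyl [(5R)-2,7-dioxo-5-(prop-1-en-2-yl)heptyl]phosphonate
Conditions: oxalic acid (aq.), THF, rt
Reagents that add atoms: water, O
Why: Mild acetal hydrolysis should free the aldehyde without touching the isopropenyl group; C7 is β to the aldehyde and cannot epimerize.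

Step 5
Reactants: 6 diethyl [(5R)-2,7-dioxo-5-(prop-1-en-2-yl)heptyl]phosphonate
Product: 8 (4R,5S)-4-(anilinooxy)-5-(prop-1-en-2-yl)cyclohept-2-en-1-one, via aminoxy aldehyde 7 (not isolated)
Conditions: PhNO, D-proline (30 mol%), MeCN, −20 °C; then dilution with MeCN (0.005 M), LiCl, iPr2NEt, 0 °C to rt
Reagents that add atoms: nitrosobenzene, O=Nc1ccccc1
Why: Enamine catalysis with D-proline (α-aminoxylation; L-proline gives the R sense) should place oxygen at C6 with S configuration under catalyst control, trans to the isopropenyl group in the ring, and the LiCl/amine Horner–Wadsworth–Emmons reaction at high dilution should then close the seven-membered enone without epimerizing the α-oxy aldehyde.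

Step 6
Reactants: 8 (4R,5S)-4-(anilinooxy)-5-(prop-1-en-2-yl)cyclohept-2-en-1-one
Product: 9 (4R,5S)-4-hydroxy-5-(prop-1-en-2-yl)cyclohept-2-en-1-one
Conditions: CuSO4·5H2O (30 mol%), MeOH, 0 °C to rt
Reagents that add atoms: none
Why: Copper-catalysed cleavage of the O–N bond of an O-alkyl-N-arylhydroxylamine is non-reducing, so the enone and the allylic C–O bond should survive and no stereocenter is touched.

Step 7
Reactants: 9 (4R,5S)-4-hydroxy-5-(prop-1-en-2-yl)cyclohept-2-en-1-one
Product: 10 (8R,9S)-9-(prop-1-en-2-yl)-1,4-dioxaspiro[4.6]undec-6-en-8-ol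
Conditions: TMSOCH2CH2OTMS, TMSOTf (cat.), CH2Cl2, −78 to −20 °C; then K2CO3, MeOH
Reagents that add atoms: 1,2-bis(trimethylsilyloxy)ethane, C[Si](C)(C)OCCO[Si](C)(C)C
Why: Aprotic silyl-transfer ketalization should mask the C10 carbonyl without moving the C1=C5 double bond, and the transient O-silyl ether is released by methanolic K2CO3.

Step 8
Reactants: 10 (8R,9S)-9-(prop-1-en-2-yl)-1,4-dioxaspiro[4.6]undec-6-en-8-ol
Product: 11 (1S,5S,6R,7R)-5-(prop-1-en-2-yl)spiro[bicyclo[5.1.0]octane-2,2'-[1,3]dioxolan]-6-ol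
Conditions: Et2Zn, CH2I2, CH2Cl2, 0 °C
Reagents that add atoms: diiodomethane, ICI
Why: Hydroxyl-directed Simmons–Smith cyclopropanation should deliver the methylene (C2) to the face syn to the C6 oxygen, trans to the isopropenyl group, which fixes the C1–C2 bond on the α face; the undirected isopropenyl group reacts much more slowly.

Step 9
Reactants: 11 (1S,5S,6R,7R)-5-(prop-1-en-2-yl)spiro[bicyclo[5.1.0]octane-2,2'-[1,3]dioxolan]-6-ol
Product: 12 O-[(1S,5S,6R,7R)-5-(prop-1-en-2-yl)spiro[bicyclo[5.1.0]octane-2,2'-[1,3]dioxolan]-6-yl] S-methyl carbonodithioate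
Conditions: NaH, THF, 0 °C; CS2; MeI
Reagents that add atoms: carbon disulfide, S=C=S; iodomethane, CI
Why: Standard xanthate formation from the sodium alkoxide turns the directing hydroxyl into a radical trigger without disturbing ketal, cyclopropane or alkene.

Step 10
Reactants: 12 O-[(1S,5S,6R,7R)-5-(prop-1-en-2-yl)spiro[bicyclo[5.1.0]octane-2,2'-[1,3]dioxolan]-6-yl] S-methyl carbonodithioate; 13 N-methoxy-N-methylmethacrylamide
Product: 14 (1S,4S,5S,7R)-10,10-(ethylenedioxy)-N-methoxy-N,4-dimethyl-7-(prop-1-en-2-yl)-cis-bicyclo[5.3.0]decane-4-carboxamide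
Conditions: 13 (8 equiv), Bu3SnH (1.3 equiv, syringe pump), AIBN (cat.), benzene, 80 °C
Reagents that add atoms: none
Why: Proposed new method: Bu3Sn• should cleave the xanthate to the C6 cyclopropylcarbinyl radical, which opens by scission of the exocyclic C5–C2 bond to the primary C2 radical and a C5=C6 double bond; C2 then adds to the methylene terminus of 13 (Giese addition, bond C2–C3), the tertiary α-carboxamide radical at C4 closes on C5 (bond C4–C5), and the C6 radical takes hydrogen from Bu3SnH, so the helper oxygen at C6 ends as a methylene. The closest known reaction types are the Barton–McCombie fragmentation of cyclopropylcarbinyl xanthates with ring opening and the tin hydride-mediated radical (3+2) annulation of homoallylic radicals with electron-poor alkenes; what is new is their union in one chain on a bicyclo[5.1.0]octane. The cyclopentane closes in the 5-exo-trig mode. C5 is fixed because the tether springs from the α-face methylene on C1 (cis ring fusion, H-5 β), and C4 because the bulkier carboxamide should take the convex position syn to H-5 while the methyl lies over C6. The step needs exocyclic rather than ring-expanding cyclopropane scission (better overlap of the C6 orbital with the exocyclic bond), addition to 13 before hydrogen transfer (slow addition of Bu3SnH, excess 13), preference of the nucleophilic C2 radical for the electron-poor alkene over the isopropenyl group, and 5-exo over 6-endo closure; the dioxolane keeps the C2 radical from the 1,2-acyl shift open to a β-keto radical.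

Step 11
Reactants: 14 (1S,4S,5S,7R)-10,10-(ethylenedioxy)-N-methoxy-N,4-dimethyl-7-(prop-1-en-2-yl)-cis-bicyclo[5.3.0]decane-4-carboxamide
Product: 15 (1S,4S,5S,7R)-10,10-(ethylenedioxy)-4-methyl-7-(prop-1-en-2-yl)-cis-bicyclo[5.3.0]decane-4-carbaldehyde
Conditions: LiAlH4, THF, −78 to 0 °C; KNaC4H4O6 (aq.)
Reagents that add atoms: none
Why: Hydride reduction of an N-methoxy-N-methylamide stops at the chelated tetrahedral adduct, which should release the aldehyde (C9') on work-up; the α carbon is quaternary and cannot epimerize.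

Step 12
Reactants: 15 (1S,4S,5S,7R)-10,10-(ethylenedioxy)-4-methyl-7-(prop-1-en-2-yl)-cis-bicyclo[5.3.0]decane-4-carbaldehyde; 16 3,5-dimethoxyphenol
Product: 19 2-{(1R)-1-[(1S,4S,5S,7R)-10,10-(ethylenedioxy)-4-methyl-7-(prop-1-en-2-yl)-cis-bicyclo[5.3.0]dec-4-yl]-3-methylbutyl}-3,5-dimethoxyphenol, via benzylic alkoxide 17 (not isolated), via ortho-quinone methide 18 (not isolated)
Conditions: 16, iBuMgBr (1.0 equiv), toluene/Et2O, 0 °C; 15, toluene, rt to 60 °C; then iBuMgBr (3 equiv), THF, 0 to 65 °C; NH4Cl (aq.)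
Reagents that add atoms: isobutylmagnesium bromide, CC(C)C[Mg]Br
Why: The bromomagnesium phenoxide should add to the aldehyde ortho to oxygen through a magnesium chelate (ortho-hydroxyalkylation), the dimagnesium salt should eliminate on warming to the ortho-quinone methide, and the isobutyl group should add 1,4 with rearomatization, anti to ring-fusion carbon C5 in the conformer that keeps the C4 methyl in the quinone methide plane (A(1,3) strain), which gives R at C9'; attack at the para position would converge after step 13.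

Step 13
Reactants: 19 2-{(1R)-1-[(1S,4S,5S,7R)-10,10-(ethylenedioxy)-4-methyl-7-(prop-1-en-2-yl)-cis-bicyclo[5.3.0]dec-4-yl]-3-methylbutyl}-3,5-dimethoxyphenol
Product: 20 (1S,4S,5S,7R)-10,10-(ethylenedioxy)-4-methyl-4-[(1R)-3-methyl-1-(2,4,6-trimethoxyphenyl)butyl]-7-(prop-1-en-2-yl)-cis-bicyclo[5.3.0]decane
Conditions: MeI, K2CO3, DMF, rt
Reagents that add atoms: iodomethane, CI
Why: Williamson O-methylation of the phenol gives the symmetric trimethoxyarene needed for the later ortho-metalations.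

Step 14
Reactants: 20 (1S,4S,5S,7R)-10,10-(ethylenedioxy)-4-methyl-4-[(1R)-3-methyl-1-(2,4,6-trimethoxyphenyl)butyl]-7-(prop-1-en-2-yl)-cis-bicyclo[5.3.0]decane
Product: 22 (1R,4S,5S,7R)-4-methyl-4-[(1R)-3-methyl-1-(2,4,6-trimethoxyphenyl)butyl]-7-(prop-1-en-2-yl)-trans-bicyclo[5.3.0]decan-10-one, via cis-fused ketone 21 (not isolated)
Conditions: 1 M HCl, THF, rt; then NaOMe, MeOH, rt
Reagents that add atoms: water, O
Why: Ketal hydrolysis followed by base equilibration at C1 (the only epimerizable stereocenter, α to the C10 ketone) should give the trans-fused hydroazulenone, expected to be the more stable isomer for a seven-ring ketone next to the ring fusion.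

Step 15
Reactants: 22 (1R,4S,5S,7R)-4-methyl-4-[(1R)-3-methyl-1-(2,4,6-trimethoxyphenyl)butyl]-7-(prop-1-en-2-yl)-trans-bicyclo[5.3.0]decan-10-one
Product: 23 (1R,4S,5S,7R,10R)-4,10-dimethyl-4-[(1R)-3-methyl-1-(2,4,6-trimethoxyphenyl)butyl]-7-(prop-1-en-2-yl)-trans-bicyclo[5.3.0]decan-10-ol
Conditions: MeAl(OC6H2-2,6-tBu2-4-Me)2 (3 equiv), toluene, −78 °C; then MeLi, −78 °C
Reagents that add atoms: methyllithium, [Li]C
Why: The bulky aluminium Lewis acid should bind the carbonyl on its open equatorial side, so methyllithium adds along the pseudo-axial trajectory on the β face (anti to the axial H-1) and the hydroxyl ends α, cis to H-1.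

Step 16
Reactants: 23 (1R,4S,5S,7R,10R)-4,10-dimethyl-4-[(1R)-3-methyl-1-(2,4,6-trimethoxyphenyl)butyl]-7-(prop-1-en-2-yl)-trans-bicyclo[5.3.0]decan-10-ol
Product: 25 5-{(1R)-1-[(1R,4S,5S,7R,10R)-10-hydroxy-4,10-dimethyl-7-(prop-1-en-2-yl)-trans-bicyclo[5.3.0]dec-4-yl]-3-methylbutyl}-2,4,6-trimethoxybenzene-1,3-dicarbaldehyde, via amino alkoxide 24 (not isolated)
Conditions: n-BuLi (2.3 equiv), TMEDA, THF, 0 °C; DMF (1.1 equiv), −78 to 0 °C; s-BuLi (1.3 equiv), −78 to −30 °C; DMF (excess); 1 M HCl (aq.) work-up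
Reagents that add atoms: N,N-dimethylformamide, CN(C)C=O
Why: Each free arene position lies between two methoxy groups and should undergo directed ortho-metalation; the first DMF adduct persists as an α-amino alkoxide that protects the first formyl group and helps direct the second lithiation, and the tertiary alcohol is carried as its alkoxide.

Step 17
Reactants: 25 5-{(1R)-1-[(1R,4S,5S,7R,10R)-10-hydroxy-4,10-dimethyl-7-(prop-1-en-2-yl)-trans-bicyclo[5.3.0]dec-4-yl]-3-methylbutyl}-2,4,6-trimethoxybenzene-1,3-dicarbaldehyde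
Product: 26 5-{(1R)-1-[(1R,4S,5S,7R,10R)-10-hydroxy-4,10-dimethyl-7-(prop-1-en-2-yl)-trans-bicyclo[5.3.0]dec-4-yl]-3-methylbutyl}-2,4,6-trihydroxybenzene-1,3-dicarbaldehyde
Conditions: NaSEt, DMF, 110 °C; then dilute HCl (aq.)
Reagents that add atoms: none
Why: Thiolate SN2 demethylation should cleave all three aryl methyl ethers, each activated by an ortho or para formyl group, under non-acidic conditions that spare the tertiary alcohol and the isopropenyl group.

**Compound list**
1 | (4R)-limonene 1,2-oxide (cis/trans mixture at the epoxide) | C=C(C)[C@@H]1CCC2(C)OC2C1 | starting material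
2 | (3R)-6-oxo-3-(prop-1-en-2-yl)heptanal | C=C(C)[C@H](CCC(C)=O)CC=O | intermediate
3 | (5R)-7,7-dimethoxy-5-(prop-1-en-2-yl)heptan-2-one | C=C(C)[C@H](CCC(C)=O)CC(OC)OC | intermediate
4 | diethyl [(5R)-7,7-dimethoxy-2-oxo-5-(prop-1-en-2-yl)heptyl]phosphonite | C=C(C)[C@H](CCC(=O)CP(OCC)OCC)CC(OC)OC | intermediate
5 | diethyl [(5R)-7,7-dimethoxy-2-oxo-5-(prop-1-en-2-yl)heptyl]phosphonate | C=C(C)[C@H](CCC(=O)CP(=O)(OCC)OCC)CC(OC)OC | intermediate
6 | diethyl [(5R)-2,7-dioxo-5-(prop-1-en-2-yl)heptyl]phosphonate | C=C(C)[C@H](CCC(=O)CP(=O)(OCC)OCC)CC=O | intermediate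
7 | diethyl [(5S,6S)-6-(anilinooxy)-2,7-dioxo-5-(prop-1-en-2-yl)heptyl]phosphonate | C=C(C)[C@H](CCC(=O)CP(=O)(OCC)OCC)[C@H](ONc1ccccc1)C=O | intermediate
8 | (4R,5S)-4-(anilinooxy)-5-(prop-1-en-2-yl)cyclohept-2-en-1-one | C=C(C)[C@@H]1CCC(=O)C=C[C@H]1ONc2ccccc2 | intermediate
9 | (4R,5S)-4-hydroxy-5-(prop-1-en-2-yl)cyclohept-2-en-1-one | C=C(C)[C@@H]1CCC(=O)C=C[C@H]1O | intermediate
10 | (8R,9S)-9-(prop-1-en-2-yl)-1,4-dioxaspiro[4.6]undec-6-en-8-ol | C=C(C)[C@@H]1CCC2(OCCO2)C=C[C@H]1O | intermediate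
11 | (1S,5S,6R,7R)-5-(prop-1-en-2-yl)spiro[bicyclo[5.1.0]octane-2,2'-[1,3]dioxolan]-6-ol | C=C(C)[C@@H]1CCC2(OCCO2)[C@H]3C[C@H]3[C@H]1O | intermediate
12 | O-[(1S,5S,6R,7R)-5-(prop-1-en-2-yl)spiro[bicyclo[5.1.0]octane-2,2'-[1,3]dioxolan]-6-yl] S-methyl carbonodithioate | C=C(C)[C@@H]1CCC2(OCCO2)[C@H]3C[C@H]3[C@H]1OC(=S)SC | intermediate
13 | N-methoxy-N-methylmethacrylamide | C=C(C)C(=O)N(C)OC | starting material
14 | (1S,4S,5S,7R)-10,10-(ethylenedioxy)-N-methoxy-N,4-dimethyl-7-(prop-1-en-2-yl)-cis-bicyclo[5.3.0]decane-4-carboxamide | C=C(C)[C@@H]1CCC2(OCCO2)[C@H]3CC[C@](C)(C(=O)N(C)OC)[C@H]3C1 | intermediate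
15 | (1S,4S,5S,7R)-10,10-(ethylenedioxy)-4-methyl-7-(prop-1-en-2-yl)-cis-bicyclo[5.3.0]decane-4-carbaldehyde | C=C(C)[C@@H]1CCC2(OCCO2)[C@H]3CC[C@](C)(C=O)[C@H]3C1 | intermediate
16 | 3,5-dimethoxyphenol | COc1cc(O)cc(OC)c1 | starting material
17 | 2-{hydroxy[(1S,4S,5S,7R)-10,10-(ethylenedioxy)-4-methyl-7-(prop-1-en-2-yl)-cis-bicyclo[5.3.0]dec-4-yl]methyl}-3,5-dimethoxyphenol (both C9' epimers; present as magnesium salt, drawn neutral) | C=C(C)[C@@H]1CCC2(OCCO2)[C@H]3CC[C@](C)(C(O)c4c(O)cc(OC)cc4OC)[C@H]3C1 | intermediate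
18 | 6-{[(1S,4S,5S,7R)-10,10-(ethylenedioxy)-4-methyl-7-(prop-1-en-2-yl)-cis-bicyclo[5.3.0]dec-4-yl]methylidene}-3,5-dimethoxycyclohexa-2,4-dien-1-one | C=C(C)[C@@H]1CCC2(OCCO2)[C@H]3CC[C@](C)(C=C4C(=O)C=C(OC)C=C4OC)[C@H]3C1 | intermediate
19 | 2-{(1R)-1-[(1S,4S,5S,7R)-10,10-(ethylenedioxy)-4-methyl-7-(prop-1-en-2-yl)-cis-bicyclo[5.3.0]dec-4-yl]-3-methylbutyl}-3,5-dimethoxyphenol | C=C(C)[C@@H]1CCC2(OCCO2)[C@H]3CC[C@](C)([C@@H](CC(C)C)c4c(O)cc(OC)cc4OC)[C@H]3C1 | intermediate
20 | (1S,4S,5S,7R)-10,10-(ethylenedioxy)-4-methyl-4-[(1R)-3-methyl-1-(2,4,6-trimethoxyphenyl)butyl]-7-(prop-1-en-2-yl)-cis-bicyclo[5.3.0]decane | C=C(C)[C@@H]1CCC2(OCCO2)[C@H]3CC[C@](C)([C@@H](CC(C)C)c4c(OC)cc(OC)cc4OC)[C@H]3C1 | intermediate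
21 | (1S,4S,5S,7R)-4-methyl-4-[(1R)-3-methyl-1-(2,4,6-trimethoxyphenyl)butyl]-7-(prop-1-en-2-yl)-cis-bicyclo[5.3.0]decan-10-one | C=C(C)[C@@H]1CCC(=O)[C@H]3CC[C@](C)([C@@H](CC(C)C)c4c(OC)cc(OC)cc4OC)[C@H]3C1 | intermediate
22 | (1R,4S,5S,7R)-4-methyl-4-[(1R)-3-methyl-1-(2,4,6-trimethoxyphenyl)butyl]-7-(prop-1-en-2-yl)-trans-bicyclo[5.3.0]decan-10-one | C=C(C)[C@@H]1CCC(=O)[C@@H]2CC[C@](C)([C@@H](CC(C)C)c3c(OC)cc(OC)cc3OC)[C@H]2C1 | intermediate
23 | (1R,4S,5S,7R,10R)-4,10-dimethyl-4-[(1R)-3-methyl-1-(2,4,6-trimethoxyphenyl)butyl]-7-(prop-1-en-2-yl)-trans-bicyclo[5.3.0]decan-10-ol | C=C(C)[C@@H]1CC[C@@](C)(O)[C@@H]2CC[C@](C)([C@@H](CC(C)C)c3c(OC)cc(OC)cc3OC)[C@H]2C1 | intermediate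
24 | mono-formyl adduct of 23 as its α-(dimethylamino) carbinol at one free arene position (present as lithium alkoxide, drawn neutral) | C=C(C)[C@@H]1CC[C@@](C)(O)[C@@H]2CC[C@](C)([C@@H](CC(C)C)c3c(OC)c(C(O)N(C)C)c(OC)cc3OC)[C@H]2C1 | intermediate
25 | 5-{(1R)-1-[(1R,4S,5S,7R,10R)-10-hydroxy-4,10-dimethyl-7-(prop-1-en-2-yl)-trans-bicyclo[5.3.0]dec-4-yl]-3-methylbutyl}-2,4,6-trimethoxybenzene-1,3-dicarbaldehyde | C=C(C)[C@@H]1CC[C@@](C)(O)[C@@H]2CC[C@](C)([C@@H](CC(C)C)c3c(OC)c(C=O)c(OC)c(C=O)c3OC)[C@H]2C1 | intermediate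
26 | 5-{(1R)-1-[(1R,4S,5S,7R,10R)-10-hydroxy-4,10-dimethyl-7-(prop-1-en-2-yl)-trans-bicyclo[5.3.0]dec-4-yl]-3-methylbutyl}-2,4,6-trihydroxybenzene-1,3-dicarbaldehyde (CNP0594576.1) | C=C(C)[C@@H]1CC[C@@](C)(O)[C@@H]2CC[C@](C)([C@@H](CC(C)C)c3c(O)c(C=O)c(O)c(C=O)c3O)[C@H]2C1 | target

**Step count**
Total: 17 steps. Longest linear sequence: 17 steps (1 to 26); 13 and 16 enter as purchased.

**Steps most likely to fail**

Step 10 (Proposed new method). The chain may break down by hydrogen transfer to the C6 or C2 radical before carbon–carbon bond formation, by ring-expanding scission of the cyclopropylcarbinyl radical, by 1,5-hydrogen transfer from the dioxolane to the C2 radical, by telomerization of 13, or by poor facial discrimination at C4. The fallback uses known chemistry and separates the two bond formations; it sets out from 11 and rejoins the route at 15. Ring-opening iodination of 11 (Ph3P, I2, imidazole; cyclopropylcarbinyl-to-homoallyl rearrangement) would give the homoallylic iodide F1. Alkylation of the lithium enolate of tert-butyl propanoate (LiN(iPr)2, THF/HMPA) with F1 would give the open-chain ester F2 (bond C2–C3). α-Selenenylation (LiN(iPr)2, PhSeBr) would give the selenide F3. Bu3SnH/AIBN would then close the cyclopentane by 5-exo cyclization of the tertiary α-ester radical onto C5=C6 (bond C4–C5) to give the bicyclic ester F4. LiAlH4 would give the primary alcohol F5, and Dess–Martin periodinane would return aldehyde 15.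

Step 12. The hindered neopentyl-type aldehyde may resist ortho-hydroxyalkylation, the magnesium alkoxide may not eliminate to the quinone methide, the organomagnesium reagent may transfer hydride to the quinone methide, or the isobutyl group may add with poor facial selectivity. The fallback is stepwise through a para-quinone methide; it sets out from 15 (with 16) and rejoins at 20. Silylation of 16 (iPr3SiCl, imidazole) would give the aryl silyl ether F6. Lithiation between the two methoxy groups (n-BuLi, TMEDA) and addition to 15 would give the benzylic alcohol F7. Desilylation (Bu4NF) and 1,6-elimination (MsCl, Et3N) would give the isolable para-quinone methide F8. 1,6-Addition of iBuMgBr catalysed by CuBr·SMe2 would give the para-phenol F9, and O-methylation (MeI, K2CO3) would give 20.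

Step 15. Methyl delivery may occur from the wrong face of the flexible cycloheptanone, or the ketone may be enolized. The fallback delivers the carbon as a methylene through a betaine and sets the methyl by reduction; it sets out from 22 and rejoins at 23. Dimethylsulfonium methylide (Me3SI, KN(SiMe3)2, THF) would attack irreversibly along the pseudo-axial trajectory to give the spiro-epoxide F10, and LiEt3BH would open it at the methylene carbon to give 23.

**Further compounds**
F1 | step 10 | (6S,9R)-6-(iodomethyl)-9-(prop-1-en-2-yl)-1,4-dioxaspiro[4.6]undec-7-ene | C=C(C)[C@@H]1CCC2(OCCO2)[C@@H](CI)C=C1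
F2 | step 10 | tert-butyl 2-methyl-4-[(6S,9R)-9-(prop-1-en-2-yl)-1,4-dioxaspiro[4.6]undec-7-en-6-yl]butanoate (both epimers at the ester α carbon) | C=C(C)[C@@H]1CCC2(OCCO2)[C@@H](CCC(C)C(=O)OC(C)(C)C)C=C1
F3 | step 10 | tert-butyl 2-methyl-2-(phenylselanyl)-4-[(6S,9R)-9-(prop-1-en-2-yl)-1,4-dioxaspiro[4.6]undec-7-en-6-yl]butanoate | C=C(C)[C@@H]1CCC2(OCCO2)[C@@H](CCC(C)([Se]c3ccccc3)C(=O)OC(C)(C)C)C=C1
F4 | step 10 | tert-butyl (1S,4S,5S,7R)-10,10-(ethylenedioxy)-4-methyl-7-(prop-1-en-2-yl)-cis-bicyclo[5.3.0]decane-4-carboxylate | C=C(C)[C@@H]1CCC2(OCCO2)[C@H]3CC[C@](C)(C(=O)OC(C)(C)C)[C@H]3C1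
F5 | step 10 | [(1S,4S,5S,7R)-10,10-(ethylenedioxy)-4-methyl-7-(prop-1-en-2-yl)-cis-bicyclo[5.3.0]dec-4-yl]methanol | C=C(C)[C@@H]1CCC2(OCCO2)[C@H]3CC[C@](C)(CO)[C@H]3C1
F6 | step 12 | (3,5-dimethoxyphenoxy)tri(propan-2-yl)silane | COc1cc(O[Si](C(C)C)(C(C)C)C(C)C)cc(OC)c1
F7 | step 12 | [(1S,4S,5S,7R)-10,10-(ethylenedioxy)-4-methyl-7-(prop-1-en-2-yl)-cis-bicyclo[5.3.0]dec-4-yl]{2,6-dimethoxy-4-[tri(propan-2-yl)silyloxy]phenyl}methanol (both C9' epimers) | C=C(C)[C@@H]1CCC2(OCCO2)[C@H]3CC[C@](C)(C(O)c4c(OC)cc(O[Si](C(C)C)(C(C)C)C(C)C)cc4OC)[C@H]3C1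
F8 | step 12 | 4-{[(1S,4S,5S,7R)-10,10-(ethylenedioxy)-4-methyl-7-(prop-1-en-2-yl)-cis-bicyclo[5.3.0]dec-4-yl]methylidene}-3,5-dimethoxycyclohexa-2,5-dien-1-one | C=C(C)[C@@H]1CCC2(OCCO2)[C@H]3CC[C@](C)(C=C4C(OC)=CC(=O)C=C4OC)[C@H]3C1
F9 | step 12 | 4-{(1R)-1-[(1S,4S,5S,7R)-10,10-(ethylenedioxy)-4-methyl-7-(prop-1-en-2-yl)-cis-bicyclo[5.3.0]dec-4-yl]-3-methylbutyl}-3,5-dimethoxyphenol | C=C(C)[C@@H]1CCC2(OCCO2)[C@H]3CC[C@](C)([C@@H](CC(C)C)c4c(OC)cc(O)cc4OC)[C@H]3C1
F10 | step 15 | spiro-epoxide of 22 at C10 (oxirane methylene on the β face, oxygen on the α face) | C=C(C)[C@@H]1CC[C@]2(CO2)[C@@H]3CC[C@](C)([C@@H](CC(C)C)c4c(OC)cc(OC)cc4OC)[C@H]3C1
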